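## Structural features

The target is a 2,3,4-trisubstituted tetrahydrofuran (ring O1, C2, C3, C4, C5H2). C2 carries a 3-hydroxy-4-methoxyphenyl group, C3 a hydroxymethyl group (carbon C9) and C4 a 3-hydroxy-4-methoxybenzoyl group (ketone carbon C7'). The three stereocentres are contiguous, (2S,3R,4S), and all-trans: aryl and aroyl lie on one face of the ring and the hydroxymethyl group on the other. Two of them can be repaired late, because C4 is α to the ketone and C2 is a benzylic ether carbon para to a methoxy group; C3 has no such handle and must be set absolutely. Fragile points are the β-alkoxy ketone (O1 is β to C7', so strong base can open the ring), the acid-ionisable C2–O1 bond, the two phenols, and the γ-hydroxy ketone, which can fold to a hemiketal when C3 and C4 are cis. The real difficulty is therefore the C2–C3 bond with absolute control at C3, between two oxygenated benzylic carbons that look alike. The key step exploits the 1,4-relationship between the C9 oxygen and C7'. Joining them as a γ-lactone across C3–C4 gives a rigid ring in which a carbene at C3 lies five atoms from the benzylic C2–H of an O1 benzyl ether, so that C–H insertion forms C2–C3, closes the ether ring cis-fused and copies the C4 configuration onto C3.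

## Logic of the disconnections

19 ⇒ 18. The two phenolic O–H bonds are replaced by O–Si bonds. Free phenols would be acylated, alkylated or deprotonated in almost every earlier operation, so they are carried masked at the cost of one final step. The forward step must cleave both silyl ethers without a base strong enough to eliminate O1 from the β-alkoxy ketone.

18 ⇒ 17. The C2–O1 bond is cut in the stereochemical sense only: C2 is inverted. The insertion chosen below is expected to place the C2 aryl group cis to C9, and C2 is the one ring carbon that can be ionised, so its configuration is left to thermodynamics. The gain is that C2 never has to be controlled kinetically. The forward step must ionise C2–O1 reversibly and reclose faster than the cation loses the C3 proton.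

17 ⇒ 15. The C7' carbonyl is taken back to a secondary alcohol and C4 is inverted (through 16). An sp3 C7'–O and a cis C3/C4 arrangement are what a lactone between C9 and the C7' oxygen requires. The gain is that C4, being α to the future ketone, can also be left to thermodynamics. The forward steps must oxidise the benzylic alcohol beside the primary one and epimerise C4 without opening the ring.

15 ⇒ 14. The bond between C9 and the C7' oxygen is re-formed, so that C9 becomes a lactone carbonyl. A flexible diol becomes a rigid cis-fused bicycle. The forward step is a lactone reduction that must spare the aryl silyl ethers.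

14 ⇒ 13. The C2–C3 bond is cut: C3 becomes a diazo carbon and C2 the benzylic CH2 of an ether. This is the strategic cut. It removes the ether ring and two stereocentres and leaves a monocyclic lactone with only C4 and C7' stereogenic. The forward step must insert into C2–H (1,5) and not shift the C4 hydrogen, and it relies on the impossibility of a trans-fused product to relay C4 to C3.

13 ⇒ 11. The C3=N2 bond is cut. The diazo group is introduced last because it is the least robust function. The forward step must activate the weakly acidic lactone α-position (through 12) without epimerising C4.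

11 ⇒ 8 + 10. The C2–O1 ether bond is cut, giving a primary alcohol and an activated benzyl donor; 10 goes back through 9 to 2. The two aryl-bearing halves are thus separated. Because 8 can shift its lactone onto the free hydroxyl under base, the forward etherification must run under acid.

8 ⇒ 7. The C5 carbinol is taken back to the acyl carbon of an imide (C5–N). This reveals a chiral auxiliary on the carbon that becomes C5. The forward reduction must distinguish the imide carbonyl from the lactone carbonyl.

7 ⇒ 5 + 2. The C4–C7' bond and the lactone C9–O bond are cut (through 6). This aldol disconnection removes both remaining stereocentres. The forward step must deliver the syn adduct in the absolute sense that makes C4 the centre which later dictates C3.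

5 ⇒ 3 + 4, and 2 ⇒ 1. The N–acyl bond and the phenolic O–Si bond are cut, arriving at three commercial compounds; both aromatic rings of 19 come from 1.

## Other disconnections considered

Alternative 1: Prins–pinacol annulation.
- **Cut:** C2–C3 and C4–C5, with C7' kept only as a formyl carbon.
- **Forward key step:** the allylic acetal A1 (a 2-aryl-4-alkenyl-1,3-dioxolane of the glyceraldehyde series) is opened by SnCl4 to the O1=C2 oxocarbenium ion. The E-alkene terminus (C3) attacks C2 in a chair, and the cation left at C4 is quenched by a pinacol-type 1,2-shift of C5, which contracts the six-membered intermediate to the tetrahydrofuran aldehyde A2.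
- **In its favour:** two ring bonds and all three stereocentres form in one operation, and with every substituent equatorial in the chair the all-trans pattern should arise directly. On this point it is better than the chosen plan, which must correct C2 and C4 afterwards. No diazo compound is needed.
- **Against it here:** the alkene is only 1,2-disubstituted and carries an allylic ester, so cyclisation passes through a secondary, inductively destabilised cation, and loss of chirality transfer through oxonia-Cope equilibration cannot be excluded. A chair analysis with the metal alkoxide equatorial calls for the 4R acetal, the less accessible enantiomeric series. A2 has C7' at the aldehyde level, so the aroyl group still needs aryl–metal addition and re-oxidation, and the pivalate must be removed from a base-sensitive β-alkoxy ketone.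
- **Comparison:** structurally both plans make C2–C3, but this one builds the ring from a chain while the chosen plan closes it on a lactone template. Mechanistically it is cationic, against carbene insertion. In step count the two are about equal (roughly a dozen operations each), since what is saved on epimerisations is spent on building the ketone.

Alternative 2: donor–acceptor cyclopropane (3+2).
- **Cut:** O1–C2 and C4–C5.
- **Forward key step:** Sn(OTf)2 binds the geminal diester of the cyclopropane A3 and polarises the bond between the aryl-bearing carbon and the malonate carbon. The oxygen of formaldehyde A4 bonds to C2 and the malonate carbon closes on the resulting oxocarbenium carbon (C5), giving the tetrahydrofuran diester A5.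
- **In its favour:** a catalytic, convergent assembly; the 4-methoxyaryl donor makes ring opening easy; C3 is carried unchanged from A3, so absolute control rests on one asymmetric cyclopropanation. C4 is not stereogenic until one ester is removed and can then settle trans, which is the equal of the thermodynamic control of C4 in the chosen plan.
- **Against it here:** such openings normally proceed with inversion at the donor carbon, which would turn the readily made trans arrangement of A3 into the 2,3-cis ether. The 2,3-trans product needs either the other relative configuration on the three-membered ring or a fully ionised benzylic carbon, so C2 is no better secured than in the chosen plan. A4 must be handled as the monomer and is less documented as a partner than aromatic aldehydes. Turning the diester of A5 into an aroyl group needs dealkoxycarbonylation (hot halide on a β-alkoxy ester) and a two- or three-step ester-to-aryl-ketone conversion.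
- **Comparison:** structurally it forms the two bonds that bring in C5 and leaves C2–C3 intact. Mechanistically it is a Lewis-acid polar cycloaddition against a carbene insertion. The total count should be about equal, with a somewhat shorter longest linear sequence because the ring is built convergently, which is an advantage over the chosen plan.

Alternative 3: palladium zwitterion (3+2).
- **Cut:** O1–C5 and C3–C4.
- **Forward key step:** zerovalent palladium generated from Pd2(dba)3 and a phosphine ionises the vinyl carbonate A6 with decarboxylation. The alkoxide on C2 adds to the terminus of the aryl vinyl ketone A7, and the enolate carbon (C4) closes on the internal carbon of the π-allyl unit (C3), giving the 3-vinyl tetrahydrofuran A8.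
- **In its favour:** it is the most convergent of the four plans. Both halves derive from 2, the aroyl group is in place from the start, and C2 enters enantiopure with its C–O bond never broken. Only the conversion of vinyl into hydroxymethyl and desilylation remain. On step count (about nine or ten operations, longest linear sequence about seven) and on redox economy it is better than the chosen plan.
- **Against it here:** zwitterions of this kind are best documented with doubly activated acceptors, whereas A7 is a weaker, polymerisation-prone acceptor. A6 carries a stereocentre next to the allyl unit, so the C3 configuration depends on a substrate/ligand match that is not established, and attack at the allyl terminus would give a seven-membered ring. Degrading the vinyl group makes C3 α to an aldehyde beside an aryl ketone and two electron-rich arenes, which endangers the one stereocentre that cannot be repaired.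
- **Comparison:** structurally it leaves C2–C3 intact and forms the C4 side of the ring. Mechanistically it is an ionic allyl-palladium cascade against a carbene insertion. It is shorter but rests on less secure precedent for this substrate class; the chosen plan is longer, but each stereocentre is auxiliary-controlled, forced by ring fusion or thermodynamically adjustable.

Key step: step 9

Remark: hydroxy ester 6 is assumed to lactonise under the mild acid named in step 3; atom labels (O1, C2–C5, C9, C7') follow the target in every intermediate, and Ar = 3-(tert-butyldimethylsilyloxy)-4-methoxyphenyl.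

## Route

Step 1
Reactants: 1 isovanillin (3-hydroxy-4-methoxybenzaldehyde)
Product: 2 3-(tert-butyldimethylsilyloxy)-4-methoxybenzaldehyde (ArCHO)
Conditions: TBSCl, imidazole, DMF, 0 °C → rt
Reagents that add atoms: tert-butyldimethylsilyl chloride (TBSCl), CC(C)(C)[Si](C)(C)Cl
Why: Imidazole-assisted O-silylation of the phenol (substitution at silicon); the aldehyde is inert and no stereocentre is involved.

Step 2
Reactants: 3 (S)-4-benzyl-2-oxazolidinone; 4 methyl 4-chloro-4-oxobutanoate
Product: 5 methyl 4-[(4S)-4-benzyl-2-oxo-1,3-oxazolidin-3-yl]-4-oxobutanoate
Conditions: n-BuLi, THF, −78 °C; then 4, −78 → 0 °C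
Reagents that add atoms: none
Why: N-Acylation of the lithiated oxazolidinone by the acid chloride, which reacts far faster than the methyl ester; the auxiliary stereocentre is untouched.

Step 3
Reactants: 5 methyl 4-[(4S)-4-benzyl-2-oxo-1,3-oxazolidin-3-yl]-4-oxobutanoate; 2 ArCHO
Product: 7 (4S)-4-benzyl-3-{[(2S,3S)-2-Ar-5-oxooxolan-3-yl]carbonyl}-1,3-oxazolidin-2-one (4,5-trans lactone), via syn-aldol hydroxy ester 6 (not isolated)
Conditions: Bu2BOTf, iPr2NEt, CH2Cl2, 0 °C; 2, −78 → 0 °C; H2O2, pH 7 buffer, MeOH, 0 °C; then PPTS (cat.), CH2Cl2, rt
Reagents that add atoms: none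
Why: Evans syn-aldol reaction followed by lactonisation: the Z boron enolate of the imide (the imide α-CH2 is enolised in preference to the ester α-CH2) adds to 2 through a closed chair (Zimmerman–Traxler) transition state on the face away from the benzyl group, which sets C4 and C7' (both S at this stage), and the benzylic hydroxyl of 6 then closes onto the methyl ester (5-exo-trig, loss of methanol) to give the trans lactone.

Step 4
Reactants: 7 (4S)-4-benzyl-3-{[(2S,3S)-2-Ar-5-oxooxolan-3-yl]carbonyl}-1,3-oxazolidin-2-one
Product: 8 (4R,5S)-5-Ar-4-(hydroxymethyl)oxolan-2-one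
Conditions: LiBH4, MeOH (1 equiv), THF, −10 → 0 °C; aq NH4Cl
Reagents that add atoms: none
Why: Chemoselective borohydride reduction of the exocyclic imide carbonyl (through the aldehyde) beside the less electrophilic lactone, with release of the auxiliary; the cold conditions and buffered quench are chosen to prevent migration of the lactone onto the new primary alcohol, and C4 keeps its configuration (4R only by change of priorities).

Step 5
Reactants: 2 ArCHO
Product: 9 [3-(tert-butyldimethylsilyloxy)-4-methoxyphenyl]methanol (ArCH2OH)
Conditions: NaBH4, MeOH, 0 °C
Reagents that add atoms: none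
Why: Borohydride reduction of the aromatic aldehyde to the benzylic alcohol; the aryl silyl ether should survive brief exposure at 0 °C.

Step 6
Reactants: 9 ArCH2OH
Product: 10 ArCH2 2,2,2-trichloroacetimidate (ArCH2O–C(=NH)CCl3)
Conditions: Cl3CCN, DBU (cat.), CH2Cl2, 0 °C
Reagents that add atoms: trichloroacetonitrile, N#CC(Cl)(Cl)Cl
Why: Base-catalysed addition of the alcohol to the nitrile (trichloroacetimidate formation).

Step 7
Reactants: 8 (4R,5S)-5-Ar-4-(hydroxymethyl)oxolan-2-one; 10 ArCH2 2,2,2-trichloroacetimidate
Product: 11 (4R,5S)-5-Ar-4-[(ArCH2O)methyl]oxolan-2-one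
Conditions: CSA (cat.), CH2Cl2, 0 °C → rt
Reagents that add atoms: none
Why: Acid-catalysed benzylation with a trichloroacetimidate: the protonated imidate releases a 4-methoxy-stabilised benzylic cation that is trapped by the primary alcohol, so no alkoxide is formed and translactonisation and epimerisation are avoided.

Step 8
Reactants: 11 (4R,5S)-5-Ar-4-[(ArCH2O)methyl]oxolan-2-one
Product: 13 (4R,5S)-5-Ar-4-[(ArCH2O)methyl]-3-diazooxolan-2-one, via 3-trifluoroacetyl lactone 12 (not isolated)
Conditions: LiN(SiMe3)2, THF, −78 °C; CF3CO2CH2CF3, −78 °C; then p-ABSA, Et3N, H2O, MeCN, rt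
Reagents that add atoms: 4-acetamidobenzenesulfonyl azide (p-ABSA), CC(=O)Nc1ccc(cc1)S(=O)(=O)N=[N+]=[N-] (the two diazo nitrogens); 2,2,2-trifluoroethyl trifluoroacetate, O=C(OCC(F)(F)F)C(F)(F)F (its trifluoroacetyl group is carried by 12 only)
Why: Regitz-type deacylative diazo transfer: the lactone enolate is trifluoroacetylated (Claisen condensation) to activate C3, the sulfonyl azide transfers N2 to the 1,3-dicarbonyl compound and the trifluoroacetyl group leaves as the N-acyl sulfonamide; C4 and C7' are not acidic under these conditions and are retained.

Step 9
Reactants: 13 (4R,5S)-5-Ar-4-[(ArCH2O)methyl]-3-diazooxolan-2-one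
Product: 14 (1S,2R,5R,6S)-2,6-di-Ar-3,7-dioxabicyclo[3.3.0]octan-8-one (cis-fused; C1 = C3, C2 = C2, C5 = C4 and C6 = C7' of the target; C2 aryl on the concave face)
Conditions: Rh2(OAc)4 (2 mol%), CH2Cl2, reflux, slow addition of 13
Reagents that add atoms: none
Why: Rh2(OAc)4, a dimer of divalent rhodium, takes up the diazo carbon and expels N2 to give an electrophilic rhodium carbene at C3. The carbene inserts into a benzylic C2–H bond of the O1 benzyl ether through a concerted, asynchronous three-centre transition state with hydride-transfer character, forming C2–C3 and releasing the catalyst; the closest known reaction type is the dirhodium-catalysed 1,5 C–H insertion of α-diazo-γ-butyrolactones into ether C–H bonds to give furofuranones. The tetrahydrofuran closes as a five-membered ring by 1,5-insertion (carbene carbon and C–H carbon linked through C4, C5 and O1), annulated onto the C3–C4 bond of the lactone. C3 is controlled by the ring fusion: a bicyclo[3.3.0] system can only be cis-fused, so the 4R centre set in step 3 dictates 3S in 14, which is the 3R centre of the target once the lactone is opened. C2 is controlled by the chair-like insertion geometry, in which the aryl group turns away from the carboxylate wall of the catalyst and ends on the concave face (2,3-cis); this centre need not be right because it is equilibrated in step 12. The selectivity needed is 1,5-insertion over 1,2-hydride shift from C4, carbene dimerisation and attack on the electron-rich arenes. The substrate secures it because C2–H is activated by both the ether oxygen and the 4-methoxyaryl ring and because every other C–H bond would require a three- or four-membered transition state; slow addition at high dilution suppresses dimerisation.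

Step 10
Reactants: 14 (1S,2R,5R,6S)-2,6-di-Ar-3,7-dioxabicyclo[3.3.0]octan-8-one
Product: 15 (2R,3R,4R)-2-Ar-3-(hydroxymethyl)-4-[(S)-Ar(hydroxy)methyl]tetrahydrofuran
Conditions: LiBH4, THF, 0 °C → rt
Reagents that add atoms: none
Why: Hydride reduction of the lactone to the diol; no stereocentre is touched, and LiBH4 is mild enough for the aryl silyl ethers.

Step 11
Reactants: 15 (2R,3R,4R)-2-Ar-3-(hydroxymethyl)-4-[(S)-Ar(hydroxy)methyl]tetrahydrofuran
Product: 17 (2R,3R,4S)-2-Ar-4-(Ar-carbonyl)-3-(hydroxymethyl)tetrahydrofuran (2,3-cis, 3,4-trans), via all-cis hydroxy ketone 16 (not isolated)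
Conditions: MnO2 (activated), CH2Cl2, rt; filter; DBU (cat.), CH2Cl2, rt
Reagents that add atoms: none
Why: Activated MnO2 oxidises the benzylic C7' alcohol selectively and leaves the saturated primary alcohol; DBU then equilibrates the α-keto centre C4 through the enolate to the more stable 3,4-trans arrangement (thermodynamic control), C2 and C3 being non-acidic.

Step 12
Reactants: 17 (2R,3R,4S)-2-Ar-4-(Ar-carbonyl)-3-(hydroxymethyl)tetrahydrofuran
Product: 18 (2S,3R,4S)-2-Ar-4-(Ar-carbonyl)-3-(hydroxymethyl)tetrahydrofuran (all-trans)
Conditions: TFA–CH2Cl2 (1:10), 0 °C → rt; then aq NaHCO3, MeOH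
Reagents that add atoms: none
Why: Acid-mediated benzylic epimerisation: protonation ionises the C2–O1 bond to a 4-methoxy-stabilised benzylic cation that is recaptured by the C5 hydroxyl, so C2 should equilibrate to the thermodynamically preferred 2,3-trans (all-trans) isomer; C3 is not involved, and the 3,4-trans ketone cannot form a hemiketal.

Step 13
Reactants: 18 (2S,3R,4S)-2-Ar-4-(Ar-carbonyl)-3-(hydroxymethyl)tetrahydrofuran
Product: 19 (2S,3R,4S)-4-(3-hydroxy-4-methoxybenzoyl)-2-(3-hydroxy-4-methoxyphenyl)-3-(hydroxymethyl)tetrahydrofuran (CNP0234761.1)
Conditions: TBAF, AcOH, THF, 0 °C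
Reagents that add atoms: none
Why: Fluoride-mediated cleavage of the two aryl silyl ethers (strong Si–F bond); buffering with acetic acid keeps the medium from becoming basic enough to open the β-alkoxy ketone or disturb C4.

## Compound list

1 | isovanillin (3-hydroxy-4-methoxybenzaldehyde) | COc1ccc(C=O)cc1O | starting material
2 | 3-(tert-butyldimethylsilyloxy)-4-methoxybenzaldehyde | COc1ccc(C=O)cc1O[Si](C)(C)C(C)(C)C | intermediate
3 | (S)-4-benzyl-2-oxazolidinone | O=C1OC[C@H](Cc2ccccc2)N1 | starting material
4 | methyl 4-chloro-4-oxobutanoate | COC(=O)CCC(=O)Cl | starting material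
5 | methyl 4-[(4S)-4-benzyl-2-oxo-1,3-oxazolidin-3-yl]-4-oxobutanoate | COC(=O)CCC(=O)N1C(=O)OC[C@@H]1Cc1ccccc1 | intermediate
6 | methyl (3S)-3-[(S)-Ar(hydroxy)methyl]-4-[(4S)-4-benzyl-2-oxo-1,3-oxazolidin-3-yl]-4-oxobutanoate (syn-aldol adduct) | COC(=O)C[C@H](C(=O)N1C(=O)OC[C@@H]1Cc1ccccc1)[C@H](O)c1ccc(OC)c(O[Si](C)(C)C(C)(C)C)c1 | intermediate
7 | (4S)-4-benzyl-3-{[(2S,3S)-2-Ar-5-oxooxolan-3-yl]carbonyl}-1,3-oxazolidin-2-one | O=C1O[C@H](c2ccc(OC)c(O[Si](C)(C)C(C)(C)C)c2)[C@@H](C(=O)N2C(=O)OC[C@@H]2Cc2ccccc2)C1 | intermediate
8 | (4R,5S)-5-Ar-4-(hydroxymethyl)oxolan-2-one | O=C1O[C@H](c2ccc(OC)c(O[Si](C)(C)C(C)(C)C)c2)[C@@H](CO)C1 | intermediate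
9 | [3-(tert-butyldimethylsilyloxy)-4-methoxyphenyl]methanol | COc1ccc(CO)cc1O[Si](C)(C)C(C)(C)C | intermediate
10 | 3-(tert-butyldimethylsilyloxy)-4-methoxybenzyl 2,2,2-trichloroacetimidate | COc1ccc(COC(=N)C(Cl)(Cl)Cl)cc1O[Si](C)(C)C(C)(C)C | intermediate
11 | (4R,5S)-5-Ar-4-[(ArCH2O)methyl]oxolan-2-one | O=C1O[C@H](c2ccc(OC)c(O[Si](C)(C)C(C)(C)C)c2)[C@@H](COCc2ccc(OC)c(O[Si](C)(C)C(C)(C)C)c2)C1 | intermediate
12 | (4R,5S)-5-Ar-4-[(ArCH2O)methyl]-3-(trifluoroacetyl)oxolan-2-one (C3 epimers and enol) | O=C1O[C@H](c2ccc(OC)c(O[Si](C)(C)C(C)(C)C)c2)[C@@H](COCc2ccc(OC)c(O[Si](C)(C)C(C)(C)C)c2)C1C(=O)C(F)(F)F | intermediate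
13 | (4R,5S)-5-Ar-4-[(ArCH2O)methyl]-3-diazooxolan-2-one | O=C1O[C@H](c2ccc(OC)c(O[Si](C)(C)C(C)(C)C)c2)[C@@H](COCc2ccc(OC)c(O[Si](C)(C)C(C)(C)C)c2)C1=[N+]=[N-] | intermediate
14 | (1S,2R,5R,6S)-2,6-di-Ar-3,7-dioxabicyclo[3.3.0]octan-8-one | O=C1O[C@H](c3ccc(OC)c(O[Si](C)(C)C(C)(C)C)c3)[C@H]2CO[C@@H](c3ccc(OC)c(O[Si](C)(C)C(C)(C)C)c3)[C@@H]12 | intermediate
15 | (2R,3R,4R)-2-Ar-3-(hydroxymethyl)-4-[(S)-Ar(hydroxy)methyl]tetrahydrofuran | O[C@H](c2ccc(OC)c(O[Si](C)(C)C(C)(C)C)c2)[C@H]1CO[C@@H](c3ccc(OC)c(O[Si](C)(C)C(C)(C)C)c3)[C@H]1CO | intermediate
16 | (2R,3R,4R)-2-Ar-4-(Ar-carbonyl)-3-(hydroxymethyl)tetrahydrofuran (all-cis) | COc1ccc(C(=O)[C@H]2CO[C@@H](c3ccc(OC)c(O[Si](C)(C)C(C)(C)C)c3)[C@H]2CO)cc1O[Si](C)(C)C(C)(C)C | intermediate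
17 | (2R,3R,4S)-2-Ar-4-(Ar-carbonyl)-3-(hydroxymethyl)tetrahydrofuran (2,3-cis, 3,4-trans) | COc1ccc(C(=O)[C@@H]2CO[C@@H](c3ccc(OC)c(O[Si](C)(C)C(C)(C)C)c3)[C@H]2CO)cc1O[Si](C)(C)C(C)(C)C | intermediate
18 | (2S,3R,4S)-2-Ar-4-(Ar-carbonyl)-3-(hydroxymethyl)tetrahydrofuran (all-trans) | COc1ccc(C(=O)[C@@H]2CO[C@H](c3ccc(OC)c(O[Si](C)(C)C(C)(C)C)c3)[C@H]2CO)cc1O[Si](C)(C)C(C)(C)C | intermediate
19 | (2S,3R,4S)-4-(3-hydroxy-4-methoxybenzoyl)-2-(3-hydroxy-4-methoxyphenyl)-3-(hydroxymethyl)tetrahydrofuran | COc1ccc(C(=O)[C@@H]2CO[C@H](c3ccc(OC)c(O)c3)[C@H]2CO)cc1O | target

## Step count and least certain steps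

Total: 13 steps. Longest linear sequence: 10 steps (steps 1, 3, 4, 7, 8, 9, 10, 11, 12, 13).

Step 9 (key step). The most likely failure is 1,2-hydride migration from C4 to the carbene carbon, or carbene dimerisation, outrunning insertion. The benzylic C–H must reach the carbene across a flexible CH2–O–CH2 tether, while a β-hydrogen sits directly beside it. Fallback (sets out from 8, uses 2, returns at 14): C2 is brought in at the carboxylic acid level and the C2–C3 bond is made by carbonyl addition instead of insertion. 2 is oxidised (NaClO2, NaH2PO4, 2-methyl-2-butene, t-BuOH–H2O) to 3-(tert-butyldimethylsilyloxy)-4-methoxybenzoic acid F1, which is esterified with 8 (EDC·HCl, DMAP, CH2Cl2, 0 °C) to the benzoate ester F2. LiN(SiMe3)2 (2.2 equiv, THF, −78 → 0 °C) should generate the lactone enolate, whose C3 adds to the ester carbonyl across the same five-atom tether (intramolecular Claisen-type acyl transfer, 5-exo-trig, necessarily cis-fused) to give the bicyclic hemiketal F3. Ionic reduction (Et3SiH, BF3·OEt2, CH2Cl2, −78 → −20 °C) of the aryl-stabilised oxocarbenium ion, with hydride entering from the convex face, should give 14. Its C2 epimer, if formed, converges at 18 in step 12.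

Step 12. Two things may go wrong. The benzylic cation may leak, by loss of the C3 proton (which would erode the only stereocentre that cannot be repaired) or by capture through the ketone oxygen. The thermodynamic bias towards 2,3-trans may also be too small for a clean result. Fallback (sets out from 17, returns at 18, no new compound): thiol-catalysed radical-chain epimerisation. A thiyl radical from (t-BuO)3SiSH (cat., di-tert-butyl hyponitrite as initiator, benzene, 60 °C) abstracts the doubly activated C2–H reversibly, so the same thermodynamic preference is reached through a planar benzylic α-oxy radical and no cation is formed.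

Step 11. The base may trigger β-elimination of the ring oxygen (retro-oxa-Michael) with reclosure through the C9 hydroxyl, or the equilibration may stall because the 3,4-cis isomer is stabilised by hemiketal formation. Fallback (sets out from 15, passes through isolated 16, returns at 18, no new compound): 15 is oxidised with MnO2 alone and 16 is isolated. A single acid treatment (TsOH·H2O, wet MeCN, 40 °C) then equilibrates C4 through the enol and C2 through the benzylic cation in one flask. No base is present, so the elimination pathway is closed, and water keeps hemiketal dehydration reversible.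

Step 4. Over-reduction of the lactone, or migration of the lactone onto the newly formed primary alkoxide, may compete with clean imide reduction. Fallback (sets out from 7, returns at 8): LiOH, H2O2 (THF–H2O, 0 °C) cleaves the imide to the lactone carboxylic acid F4 with recovery of 3; any ring-opened hydroxy acid relactonises on acidification. BH3·SMe2 (THF, 0 °C → rt) then reduces the carboxylic acid chemoselectively to 8 under non-basic conditions.

Step 7. The highly ionisable imidate may self-condense (Friedel–Crafts oligomerisation) before the hindered primary alcohol captures the cation. Fallback (sets out from 8, uses 2 directly, returns at 11; 9 and 10 are then not needed): 8 is silylated (TMSCl, imidazole, CH2Cl2, 0 °C) to the trimethylsilyl ether F5. Reductive etherification of F5 with 2 (Et3SiH, TMSOTf (cat.), CH2Cl2, −78 °C) proceeds through the mixed silyl acetal and its oxocarbenium ion to 11. It is held in reserve because the ether product can itself ionise and be over-reduced.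

## Further compounds

F1 | step 9 | 3-(tert-butyldimethylsilyloxy)-4-methoxybenzoic acid | COc1ccc(C(=O)O)cc1O[Si](C)(C)C(C)(C)C
F2 | step 9 | [(2S,3R)-2-Ar-5-oxooxolan-3-yl]methyl 3-(tert-butyldimethylsilyloxy)-4-methoxybenzoate | O=C1O[C@H](c2ccc(OC)c(O[Si](C)(C)C(C)(C)C)c2)[C@@H](COC(=O)c2ccc(OC)c(O[Si](C)(C)C(C)(C)C)c2)C1
F3 | step 9 | (1S,5R,6S)-2,6-di-Ar-2-hydroxy-3,7-dioxabicyclo[3.3.0]octan-8-one (hemiketal, C2 unassigned) | O=C1O[C@H](c3ccc(OC)c(O[Si](C)(C)C(C)(C)C)c3)[C@H]2COC(O)(c3ccc(OC)c(O[Si](C)(C)C(C)(C)C)c3)[C@@H]12
F0 | step 12 | none | none
F0 | step 11 | none | none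
F4 | step 4 | (2S,3S)-2-Ar-5-oxooxolane-3-carboxylic acid | O=C1O[C@H](c2ccc(OC)c(O[Si](C)(C)C(C)(C)C)c2)[C@@H](C(=O)O)C1
F5 | step 7 | (4R,5S)-5-Ar-4-[(trimethylsilyloxy)methyl]oxolan-2-one | O=C1O[C@H](c2ccc(OC)c(O[Si](C)(C)C(C)(C)C)c2)[C@@H](CO[Si](C)(C)C)C1
A1 | alternative 1 | (4R)-2-Ar-4-[(E)-3-(pivaloyloxy)prop-1-en-1-yl]-1,3-dioxolane (acetal carbon unassigned) | CC(C)(C)C(=O)OC/C=C/[C@@H]1COC(c2ccc(OC)c(O[Si](C)(C)C(C)(C)C)c2)O1
A2 | alternative 1 | (2S,3R,4S)-2-Ar-3-(pivaloyloxymethyl)tetrahydrofuran-4-carbaldehyde | O=C[C@@H]1CO[C@H](c2ccc(OC)c(O[Si](C)(C)C(C)(C)C)c2)[C@H]1COC(=O)C(C)(C)C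
A3 | alternative 2 | dimethyl (2S,3R)-2-Ar-3-[(tert-butyldimethylsilyloxy)methyl]cyclopropane-1,1-dicarboxylate (trans) | COC(=O)C1(C(=O)OC)[C@H](c2ccc(OC)c(O[Si](C)(C)C(C)(C)C)c2)[C@H]1CO[Si](C)(C)C(C)(C)C
A4 | alternative 2 | formaldehyde | C=O
A5 | alternative 2 | dimethyl (2S,3R)-2-Ar-3-[(tert-butyldimethylsilyloxy)methyl]tetrahydrofuran-4,4-dicarboxylate | COC(=O)C1(C(=O)OC)CO[C@H](c2ccc(OC)c(O[Si](C)(C)C(C)(C)C)c2)[C@H]1CO[Si](C)(C)C(C)(C)C
A6 | alternative 3 | (4R,5R)-4-Ar-5-ethenyl-1,3-dioxolan-2-one | O=C1O[C@H](C=C)[C@@H](c2ccc(OC)c(O[Si](C)(C)C(C)(C)C)c2)O1
A7 | alternative 3 | 1-Ar-prop-2-en-1-one | C=CC(=O)c1ccc(OC)c(O[Si](C)(C)C(C)(C)C)c1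
A8 | alternative 3 | (2S,3S,4S)-2-Ar-4-(Ar-carbonyl)-3-ethenyltetrahydrofuran (all-trans) | COc1ccc(C(=O)[C@@H]2CO[C@H](c3ccc(OC)c(O[Si](C)(C)C(C)(C)C)c3)[C@H]2C=C)cc1O[Si](C)(C)C(C)(C)C
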